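The earlier runs and the new flask stem from a simulated flask with constants of no real substance; scatter was added.

Left-handed product is what the readings follow: it stays out of sight at first, then climbs faster and faster.

| flask | left-handed substrate | right-handed substrate | partner | precatalyst | remark | time |
|---|---|---|---|---|---|---|
| north-west | 0.081 M | 0.081 M | 0.232 M (fed, over 10 h) | 0.41 mM | run made earlier; the fed solution adds 0.50 times the starting volume |  |
| north | 0.13 M | 0.13 M | 0.232 M (fed, over 10 h) | 0.41 mM | run made earlier; the fed solution adds 0.50 times the starting volume |  |
| flask | 0.058 M | 0.058 M | 0.232 M (fed, over 10 h) | 0.41 mM | the fed solution adds 0.50 times the starting volume | 2.5 d |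

| run | time / h | left-handed substrate / % | left-handed product / % |
|---|---|---|---|
| north-west | 3.00 | 50 | 0 |
| north-west | 5.00 | 50 | 0 |
| north-west | 8.00 | 51 | 0 |
| north-west | 12.0 | 51 | 3 |
| north-west | 20.0 | 46 | 5 |
| north-west | 40.0 | 33 | 19 |
| north | 2.50 | 47 | 3 |
| north | 8.00 | 51 | 0 |
| north | 12.0 | 47 | 2 |
| north | 20.0 | 46 | 5 |
| north | 30.0 | 37 | 9 |
| north | 40.0 | 32 | 16 |

(scatter of a reading: 1.5 percentage points)
* which holds at 2.5 d: what has brought the reaction to rest, or that it has not come to rest (no working catalyst is left / it is still moving / all of the left-handed substrate has reacted / the partner has run out first / forward and back rates have come level)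
* share of the left-handed substrate and right-handed substrate together used up at 2.5 d
* left-handed product at 2.5 d, in percent of the left-handed substrate and right-handed substrate together charged
* right-handed substrate at 2.5 d, in percent of the left-handed substrate and right-handed substrate together charged
- catalyst is single-handed; left-handed substrate and right-handed substrate are mirror images of each other, charged as a racemate, each of them at the stated concentration
- charges are per starting volume, the dose included; the dosed solution carries all of it
- the reaction counts as stopped when no species that holds the left-handed substrate and right-handed substrate together changes by six tenths of a point or more over the second half of the time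

From 20.0 h to 40.0 h the time grows 2.00-fold, while the product, read at 5% in both runs, reaches a mean of 17.5%. That is 3.50-fold, close to the 4.00 of a square law. So the rate starts near zero and rises, as if catalyst were being built at a steady pace. The two runs differ 1.60-fold in substrate, yet their percentages differ by 3 percentage points at most at 40.0 h, against a scatter of 1.5 points per reading. The flask has the same partner and precatalyst, so this reckoning reads it on the same percentage curve.

That curve draws on a pool of 50%, the left-handed substrate. This reckoning takes product as the pool times one minus the exponential of minus the squared ratio of time to a ramp time, and the mean reading gives 60.9 h. The slope starts at zero. At 10 h the curve stands at 1.33%, inside the scatter, which is the flat start (induction period). The steepest point comes at 43.1 h, at 19.7%. At 60 h the curve gives 31.0%, having gained 20 points over the second half, so on this curve the flask is still moving. The readings hold no right-handed substrate, so this reckoning commits to nothing there.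

The forecast reads: it is still moving, 28% used up, 27% left-handed product, 49% right-handed substrate; “nothing yet shows catalyst death or equilibrium”.

The flask gives: it is still moving, 52.8% used up, 31.2% left-handed product, 26.1% right-handed substrate.

    partner + catalyst + left-handed substrate → catalyst + left-handed product (k = 1000 M⁻² h⁻¹)
    partner + catalyst + right-handed substrate → catalyst + right-handed product (k = 620 M⁻² h⁻¹)
    left-handed substrate ⇌ right-handed substrate (k = 0.0130 h⁻¹)
    partner + precatalyst → catalyst + spent reagent (k = 0.180 M⁻¹ h⁻¹)

The ramp reckoning stood at 31.0% for the product. In the flask, catalyst rose from 14.6% of its charge at 0.417 d to 49.6% at 1.25 d and 74.4% at 2.50 d. A neighbouring flask holds 7.0 × 10⁻⁴ M of precatalyst, all else as here. Taking catalyst as built in proportion to precatalyst, the ramp time shrinks by the square root of that ratio to 46.6 h, which gives 40.5% of product; the computed neighbouring flask holds 39.7%.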